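**Retrosynthetic overview**

- The diacid comes from its dimethyl ester; the ten-membered ring comes from a ring expansion in which fluoride cleaves the ring-fusion C–C bond of a cis-fused hexahydronaphthalene carrying CH2SiMe3 on a fusion carbon. This one event creates the exocyclic methylene and the (1E,3Z)-diene ester.
- That bicycle comes from annulating ring A onto a ring-B allylsilane with a 2-pyrone ([4+2], then loss of CO2).
- The allylsilane comes from an alkenyl nonaflate and a Me3SiCH2–zinc reagent; the nonaflate comes from the regiospecific silyl enol ether of a Mukaiyama–Michael addition that builds the quaternary centre anti to the ester.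
- The enone, (R)-methyl 2-methyl-4-oxocyclohex-2-ene-1-carboxylate, comes from a catalytic asymmetric Diels–Alder reaction (sets the CH–CO2Me centre) followed by Saegusa oxidation.
- Ring order: ring B (Diels–Alder), then ring A (pyrone annulation), then both are merged into the ten-membered carbocycle.

Assumption: (E)-pent-3-en-2-one, methyl acrylate, 1-(furan-3-yl)ethan-1-one and 3-bromo-2H-pyran-2-one are bought; locants in a name follow that compound's own numbering.

**Route**

Step 1
Reactants: 1 (E)-pent-3-en-2-one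
Product: 2 triisopropyl{[(3E)-penta-1,3-dien-2-yl]oxy}silane
Conditions: TIPSOTf, Et3N, CH2Cl2, 0 °C
Reagents that add atoms: triisopropylsilyl trifluoromethanesulfonate, CC(C)[Si](C(C)C)(C(C)C)OS(=O)(=O)C(F)(F)F
Why: Soft enolisation of the methyl ketone on its CH3 side and O-silylation (silyl dienol ether formation) give the cross-conjugated 2-silyloxy diene with the (E)-propenyl unit untouched; no stereocentre is formed.

Step 2
Reactants: 2 triisopropyl{[(3E)-penta-1,3-dien-2-yl]oxy}silane; 3 methyl acrylate
Product: 4 methyl (1R,2S)-2-methyl-4-[(triisopropylsilyl)oxy]cyclohex-3-ene-1-carboxylate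
Conditions: (S)-B-(o-tolyl)oxazaborolidine from (S)-α,α-diphenylprolinol, activated with HNTf2 (10 mol %), CH2Cl2, −78 → −40 °C
Reagents that add atoms: none
Why: Catalytic enantioselective Diels–Alder reaction in which the protonated oxazaborolidine shields one acrylate face so that C1 is set as R (sense assigned by analogy with butadiene–acrylate additions under this catalyst class, the antipodal catalyst being used if it proves opposite), the silyloxy group directs "para" and the terminal methyl "ortho", and the endo mode gives the cis 2-methyl group that is erased in step 3.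

Step 3
Reactants: 4 methyl (1R,2S)-2-methyl-4-[(triisopropylsilyl)oxy]cyclohex-3-ene-1-carboxylate
Product: 5 methyl (1R)-2-methyl-4-oxocyclohex-2-ene-1-carboxylate
Conditions: Pd(OAc)2 (1.05 equiv), MeCN, 40 °C
Reagents that add atoms: none
Why: Saegusa–Ito oxidation, in which the palladium enolate formed from the silyl enol ether undergoes β-hydride elimination toward C2, gives the enone regiospecifically under non-basic conditions that leave the C1 stereocentre intact.

Step 4
Reactants: 6 1-(furan-3-yl)ethan-1-one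
Product: 7 {[1-(furan-3-yl)ethenyl]oxy}trimethylsilane
Conditions: TMSOTf, Et3N, CH2Cl2, 0 °C
Reagents that add atoms: trimethylsilyl trifluoromethanesulfonate, C[Si](C)(C)OS(=O)(=O)C(F)(F)F
Why: Soft enolisation and O-silylation of the methyl ketone (silyl enol ether formation); no stereocentre is formed.

Step 5
Reactants: 5 methyl (1R)-2-methyl-4-oxocyclohex-2-ene-1-carboxylate; 7 {[1-(furan-3-yl)ethenyl]oxy}trimethylsilane
Product: 8 methyl (1R,2R)-2-[2-(furan-3-yl)-2-oxoethyl]-2-methyl-4-[(trimethylsilyl)oxy]cyclohex-3-ene-1-carboxylate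
Conditions: Me3SiNTf2 (5 mol %), CH2Cl2, −78 °C; Et3N quench, used crude
Reagents that add atoms: none
Why: Mukaiyama–Michael addition in which the enol silane attacks the β-carbon anti to the pseudo-axial C1 ester, so the quaternary centre forms with the acylmethyl group trans and the methyl cis to the ester, while silyl transfer keeps the enolate regiochemistry as the C3=C4 silyl enol ether.

Step 6
Reactants: 8 methyl (1R,2R)-2-[2-(furan-3-yl)-2-oxoethyl]-2-methyl-4-[(trimethylsilyl)oxy]cyclohex-3-ene-1-carboxylate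
Product: 9 methyl (1R,2R)-2-[2-(furan-3-yl)-2-oxoethyl]-2-methyl-4-{[(nonafluorobutyl)sulfonyl]oxy}cyclohex-3-ene-1-carboxylate
Conditions: C4F9SO2F (1.3 equiv), Bu4NF (10 mol %), THF, 0 °C
Reagents that add atoms: nonafluorobutane-1-sulfonyl fluoride, O=S(=O)(F)C(F)(F)C(F)(F)C(F)(F)C(F)(F)F
Why: Fluoride-catalysed conversion of the silyl enol ether into the alkenyl nonaflate keeps the double-bond position, spares the aryl ketone because free enolate is present only in catalytic amount, and leaves both stereocentres untouched.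

Step 7
Reactants: 9 methyl (1R,2R)-2-[2-(furan-3-yl)-2-oxoethyl]-2-methyl-4-{[(nonafluorobutyl)sulfonyl]oxy}cyclohex-3-ene-1-carboxylate
Product: 10 methyl (1R,2R)-2-[2-(furan-3-yl)-2-oxoethyl]-2-methyl-4-[(trimethylsilyl)methyl]cyclohex-3-ene-1-carboxylate
Conditions: Me3SiCH2MgCl + ZnCl2 (THF, 0 °C); then 9, Pd(PPh3)4 (5 mol %), THF, 50 °C
Reagents that add atoms: (trimethylsilyl)methylmagnesium chloride, C[Si](C)(C)C[Mg]Cl
Why: Negishi cross-coupling of the alkenyl nonaflate with the (trimethylsilyl)methylzinc reagent gives the allylsilane, the organozinc tolerating ketone and ester, with the stereocentres untouched.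

Step 8
Reactants: 11 3-bromo-2H-pyran-2-one
Product: 12 methyl 2-oxo-2H-pyran-3-carboxylate
Conditions: Pd(OAc)2 (5 mol %), Xantphos (6 mol %), CO (1 atm), MeOH (5 equiv), i-Pr2NEt, PhMe, 70 °C
Reagents that add atoms: carbon monoxide, [C-]#[O+]; methanol, CO
Why: Palladium-catalysed alkoxycarbonylation of the vinylic bromide installs the ester that makes the pyrone a strongly electron-poor diene.

Step 9
Reactants: 10 methyl (1R,2R)-2-[2-(furan-3-yl)-2-oxoethyl]-2-methyl-4-[(trimethylsilyl)methyl]cyclohex-3-ene-1-carboxylate; 12 methyl 2-oxo-2H-pyran-3-carboxylate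
Product: 14 dimethyl (4aS,5R,6R,8aS)-5-[2-(furan-3-yl)-2-oxoethyl]-5-methyl-8a-[(trimethylsilyl)methyl]-4a,5,6,7,8,8a-hexahydronaphthalene-1,6-dicarboxylate, via bridged lactone cycloadduct 13 (not isolated)
Conditions: 12 (3 equiv), BHT, PhMe, 110 °C, sealed tube
Reagents that add atoms: none
Why: Inverse-electron-demand Diels–Alder reaction of the 2-pyrone with the nucleophilic allylsilane (the CH carbon bonds to pyrone C6, the silylmethyl-bearing carbon to pyrone C3), then retro-Diels–Alder loss of CO2, gives the cis-fused cyclohexadiene; the two new fusion centres (addition anti to the axial methyl expected, the other cis-fused isomer converging) are destroyed in step 10.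

Step 10
Reactants: 14 dimethyl (4aS,5R,6R,8aS)-5-[2-(furan-3-yl)-2-oxoethyl]-5-methyl-8a-[(trimethylsilyl)methyl]-4a,5,6,7,8,8a-hexahydronaphthalene-1,6-dicarboxylate
Product: 16 dimethyl (1E,3Z,6S,7R)-6-[2-(furan-3-yl)-2-oxoethyl]-6-methyl-10-methylidenecyclodeca-1,3-diene-1,7-dicarboxylate, via tetrabutylammonium ester trienolate 15 (not isolated)
Conditions: Bu4NF (anhydrous, 2 equiv), t-BuOH (3 equiv), DMF, 25 → 60 °C; AcOH
Reagents that add atoms: none
Why: Proposed new method: fluoride attack on silicon makes the C–Si bond a carbanion equivalent antiperiplanar to the doubly allylic C4a–C8a bond, whose σ* is conjugated with the dienoate, so a Grob-type (retro-Michael, E1cB-like) fragmentation expels the ester trienolate, opens ring B into the ten-membered ring and forms the exocyclic methylene, and base-equilibrated protonation at the ε-carbon gives the conjugated (1E,3Z)-diene ester with both stereocentres untouched; the closest known reaction types are fluoride-induced 1,4-eliminations of (silylmethyl)arenes, silyl- or stannyl-triggered Grob fragmentations and fluoride opening of (silylmethyl)cyclopropyl ketones, none of which cleaves an unstrained C–C bond into an extended ester enolate.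

Step 11
Reactants: 16 dimethyl (1E,3Z,6S,7R)-6-[2-(furan-3-yl)-2-oxoethyl]-6-methyl-10-methylidenecyclodeca-1,3-diene-1,7-dicarboxylate
Product: 17 (1E,3Z,6S,7R)-6-[2-(furan-3-yl)-2-oxoethyl]-6-methyl-10-methylidenecyclodeca-1,3-diene-1,7-dicarboxylic acid
Conditions: LiOH·H2O, THF/MeOH/H2O, 40 °C; 1 M HCl to pH 2
Reagents that add atoms: lithium hydroxide, [Li+].[OH-]
Why: Saponification of both methyl esters and acidification give the diacid, the C7 carboxylate formed first protecting that centre from epimerisation.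

**Compound list**

1 | (E)-pent-3-en-2-one | C/C=C/C(C)=O | starting material
2 | triisopropyl{[(3E)-penta-1,3-dien-2-yl]oxy}silane | C/C=C/C(=C)O[Si](C(C)C)(C(C)C)C(C)C | intermediate
3 | methyl acrylate | C=CC(=O)OC | starting material
4 | methyl (1R,2S)-2-methyl-4-[(triisopropylsilyl)oxy]cyclohex-3-ene-1-carboxylate | CC(C)[Si](C(C)C)(C(C)C)OC1=C[C@H](C)[C@H](C(=O)OC)CC1 | intermediate
5 | methyl (1R)-2-methyl-4-oxocyclohex-2-ene-1-carboxylate | O=C1CC[C@@H](C(=O)OC)C(C)=C1 | intermediate
6 | 1-(furan-3-yl)ethan-1-one | CC(=O)c1ccoc1 | starting material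
7 | {[1-(furan-3-yl)ethenyl]oxy}trimethylsilane | C=C(O[Si](C)(C)C)c1ccoc1 | intermediate
8 | methyl (1R,2R)-2-[2-(furan-3-yl)-2-oxoethyl]-2-methyl-4-[(trimethylsilyl)oxy]cyclohex-3-ene-1-carboxylate | C[Si](C)(C)OC1=C[C@@](C)(CC(=O)c2ccoc2)[C@H](C(=O)OC)CC1 | intermediate
9 | methyl (1R,2R)-2-[2-(furan-3-yl)-2-oxoethyl]-2-methyl-4-{[(nonafluorobutyl)sulfonyl]oxy}cyclohex-3-ene-1-carboxylate | O=S(=O)(OC1=C[C@@](C)(CC(=O)c2ccoc2)[C@H](C(=O)OC)CC1)C(F)(F)C(F)(F)C(F)(F)C(F)(F)F | intermediate
10 | methyl (1R,2R)-2-[2-(furan-3-yl)-2-oxoethyl]-2-methyl-4-[(trimethylsilyl)methyl]cyclohex-3-ene-1-carboxylate | C[Si](C)(C)CC1=C[C@@](C)(CC(=O)c2ccoc2)[C@H](C(=O)OC)CC1 | intermediate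
11 | 3-bromo-2H-pyran-2-one | O=C1OC=CC=C1Br | starting material
12 | methyl 2-oxo-2H-pyran-3-carboxylate | COC(=O)C1=CC=COC1=O | intermediate
13 | bridged lactone cycloadduct: pyrone C6 bonded to C3 and pyrone C3 to C4 of 10, giving a 2-oxabicyclo[2.2.2]oct-5-en-3-one fused to the cyclohexane, with CO2Me on the bridgehead next to the C–CH2SiMe3 carbon (ring-B centres as in 10; the four new centres form as a mixture) | C[Si](C)(C)CC12CC[C@@H](C(=O)OC)[C@](C)(CC(=O)c3ccoc3)C1C1C=CC2(C(=O)OC)C(=O)O1 | intermediate
14 | dimethyl (4aS,5R,6R,8aS)-5-[2-(furan-3-yl)-2-oxoethyl]-5-methyl-8a-[(trimethylsilyl)methyl]-4a,5,6,7,8,8a-hexahydronaphthalene-1,6-dicarboxylate (cis-fused; expected major face drawn) | C[Si](C)(C)C[C@@]12CC[C@@H](C(=O)OC)[C@](C)(CC(=O)c3ccoc3)[C@@H]1C=CC=C2C(=O)OC | intermediate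
15 | tetrabutylammonium ester trienolate of 16 (enolate delocalised over the ring diene; ring double-bond geometry not fixed) | C=C1CC[C@@H](C(=O)OC)[C@](C)(CC(=O)c2ccoc2)C=CC=CC1=C([O-])OC.CCCC[N+](CCCC)(CCCC)CCCC | intermediate
16 | dimethyl (1E,3Z,6S,7R)-6-[2-(furan-3-yl)-2-oxoethyl]-6-methyl-10-methylidenecyclodeca-1,3-diene-1,7-dicarboxylate | C=C1CC[C@@H](C(=O)OC)[C@](C)(CC(=O)c2ccoc2)C/C=C\C=C/1C(=O)OC | intermediate
17 | (1E,3Z,6S,7R)-6-[2-(furan-3-yl)-2-oxoethyl]-6-methyl-10-methylidenecyclodeca-1,3-diene-1,7-dicarboxylic acid | C=C1CC[C@@H](C(=O)O)[C@](C)(CC(=O)c2ccoc2)C/C=C\C=C/1C(=O)O | target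

**Step count and risks**

Total step count: 11. Longest linear sequence: 9 (steps 1, 2, 3, 5, 6, 7, 9, 10, 11).

Steps most likely to fail:

Step 10 (the proposed new fragmentation; an unactivated CH2–SiMe3 group may not respond to fluoride). The fallback uses known chemistry and sets out from 14. Irradiation (300 nm, THF, −40 °C) brings about the photochemical conrotatory ring opening that cyclohexa-1,3-dienes are known to undergo (the provitamin D type). This gives the ten-membered trienyl allylsilane dimethyl (7R,8R)-7-[2-(furan-3-yl)-2-oxoethyl]-7-methyl-1-[(trimethylsilyl)methyl]cyclodeca-1,3,5-triene-2,8-dicarboxylate F1, in which silicon is now allylic and γ to the ester. Bu4NF added cold then desilylates it in the way known for γ-silyl enoates, giving the same trienolate 15; protonation rejoins the route at 16.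

Step 9 (cycloaddition of a hindered trisubstituted allylsilane next to a quaternary carbon). The fallback sets out from 10 and 11 and builds ring A with a halogen placeholder. The unsubstituted bromopyrone 11, which puts the smaller bromine at the congested bond-forming carbon, is used as the diene (12 kbar, CH2Cl2, then 100 °C). Via the bromo lactone cycloadduct F2 and loss of CO2 this gives methyl (1R,2R)-5-bromo-1-[2-(furan-3-yl)-2-oxoethyl]-1-methyl-4a-[(trimethylsilyl)methyl]-1,2,3,4,4a,8a-hexahydronaphthalene-2-carboxylate F3. Its vinylic bromide is then methoxycarbonylated (Pd(OAc)2, Xantphos, CO, MeOH, i-Pr2NEt), coming back at 14.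

Step 5 (quaternary centre by Mukaiyama–Michael addition; conversion and anti selectivity uncertain). The fallback sets out from 5 and 6. Ketone 6 is condensed with Me2NNH2 to (E)-2-[1-(furan-3-yl)ethylidene]-1,1-dimethylhydrazine F4. F4 is lithiated (LDA) and transferred to copper (CuBr·SMe2), and the aza-enolate cuprate is added to 5. The resulting enolate is trapped in situ with PhNTf2 as methyl (1R,2R)-2-[2-(2,2-dimethylhydrazinylidene)-2-(furan-3-yl)ethyl]-2-methyl-4-{[(trifluoromethyl)sulfonyl]oxy}cyclohex-3-ene-1-carboxylate F5. Kumada coupling with Me3SiCH2MgCl (Pd(PPh3)4) gives methyl (1R,2R)-2-[2-(2,2-dimethylhydrazinylidene)-2-(furan-3-yl)ethyl]-2-methyl-4-[(trimethylsilyl)methyl]cyclohex-3-ene-1-carboxylate F6, and CuCl2 in aqueous THF at pH 7 cleaves the hydrazone, coming back at 10.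

**Further compounds**

F1 | step 10 | dimethyl (7R,8R)-7-[2-(furan-3-yl)-2-oxoethyl]-7-methyl-1-[(trimethylsilyl)methyl]cyclodeca-1,3,5-triene-2,8-dicarboxylate (terminal ring double-bond geometry as formed) | C[Si](C)(C)CC1=C(C(=O)OC)C=CC=C[C@@](C)(CC(=O)c2ccoc2)[C@H](C(=O)OC)CC1
F2 | step 9 | bromo lactone cycloadduct (as 13 with Br in place of the bridgehead CO2Me) | C[Si](C)(C)CC12CC[C@@H](C(=O)OC)[C@](C)(CC(=O)c3ccoc3)C1C1C=CC2(Br)C(=O)O1
F3 | step 9 | methyl (1R,2R)-5-bromo-1-[2-(furan-3-yl)-2-oxoethyl]-1-methyl-4a-[(trimethylsilyl)methyl]-1,2,3,4,4a,8a-hexahydronaphthalene-2-carboxylate (cis-fused, fusion as in 14) | C[Si](C)(C)C[C@@]12CC[C@@H](C(=O)OC)[C@](C)(CC(=O)c3ccoc3)[C@@H]1C=CC=C2Br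
F4 | step 5 | (E)-2-[1-(furan-3-yl)ethylidene]-1,1-dimethylhydrazine | C/C(=N\N(C)C)c1ccoc1
F5 | step 5 | methyl (1R,2R)-2-[2-(2,2-dimethylhydrazinylidene)-2-(furan-3-yl)ethyl]-2-methyl-4-{[(trifluoromethyl)sulfonyl]oxy}cyclohex-3-ene-1-carboxylate | O=S(=O)(OC1=C[C@@](C)(CC(=NN(C)C)c2ccoc2)[C@H](C(=O)OC)CC1)C(F)(F)F
F6 | step 5 | methyl (1R,2R)-2-[2-(2,2-dimethylhydrazinylidene)-2-(furan-3-yl)ethyl]-2-methyl-4-[(trimethylsilyl)methyl]cyclohex-3-ene-1-carboxylate | C[Si](C)(C)CC1=C[C@@](C)(CC(=NN(C)C)c2ccoc2)[C@H](C(=O)OC)CC1
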